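**Retrosynthetic overview**
- The target comes from a fully protected depside (ring A as bis-benzyl ether, ring B as benzyl ester and C4 silyl ether) by fluoride desilylation and hydrogenolysis.
- Ring B, formed last, is cut at C1–C2 and C5–C6 (Alder–Rickert benzannulation) into benzyl hex-2-ynoate (C1, C6) and a dimedone-derived cyclohexadiene; its CH2–CMe2 bridge leaves as 2-methylpropene.
- The strategy rests on the three contiguous, mutually different oxygens of ring B (C2–OMe, C3–O-aroyl, C4–OH) between the C1 carboxyl and C5–H/C6–propyl. They map onto a 1-methoxy-2-aroyloxy-3-silyloxy diene plus a 2-alkynoate, so no pyrogallol has to be differentiated.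
- The diene comes from kinetic silylation and O-methylation of symmetric 2-aroyloxydimedone, itself from Rh2(OAc)4-catalysed O–H insertion of the ring A acid into 2-diazodimedone; the depside C–O bond is made there, not by acylation.
- Ring A, formed first, comes from Michael–Claisen annulation of dimethyl malonate with (E)-hept-3-en-2-one, then aromatisation, benzylation and saponification.

Key step: step 10

Remark: ring B is numbered from its carboxyl carbon (C1 CO2H, C2 OMe, C3 aroyloxy, C4 OH, C5 H, C6 propyl). The target has no stereocentre; the sp3 centres of 3, 4, 5 and 17 are racemic and are erased on aromatisation.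

**Route**

Step 1
Reactants: 1 dimethyl malonate; 2 (E)-hept-3-en-2-one
Product: 4 methyl 2-hydroxy-4-oxo-6-propylcyclohex-2-ene-1-carboxylate (racemic; enol form of the 2,4-dione), via Michael adduct 3 (not isolated)
Conditions: NaOMe, MeOH, reflux; then aq. HCl
Reagents that add atoms: none
Why: Michael addition of the malonate anion to the enone β-carbon is followed by intramolecular Claisen (Dieckmann-type) condensation of the methyl-ketone enolate on one ester to close the six-membered ring; the two sp3 centres formed are not controlled and are removed in step 2.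

Step 2
Reactants: 4 methyl 2-hydroxy-4-oxo-6-propylcyclohex-2-ene-1-carboxylate
Product: 6 methyl 2,4-dihydroxy-6-propylbenzoate, via 3-bromo dione ester 5 (not isolated)
Conditions: Br2 (1.0 equiv), DMF, 0 °C, then 80 °C
Reagents that add atoms: none
Why: Bromination of the 1,3-dione enol at C3 and thermal loss of HBr through the bis-enol should give the resorcinol ring (oxidative aromatisation by halogenation–dehydrohalogenation) with the ester retained.

Step 3
Reactants: 6 methyl 2,4-dihydroxy-6-propylbenzoate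
Product: 7 methyl 2,4-bis(benzyloxy)-6-propylbenzoate
Conditions: BnBr, K2CO3, DMF, 60 °C
Reagents that add atoms: benzyl bromide, BrCc1ccccc1
Why: Williamson etherification of both phenols; warming is needed for the hydrogen-bonded C2 hydroxyl.

Step 4
Reactants: 7 methyl 2,4-bis(benzyloxy)-6-propylbenzoate
Product: 8 2,4-bis(benzyloxy)-6-propylbenzoic acid
Conditions: KOH, DMSO/H2O, 100 °C; then aq. HCl
Reagents that add atoms: potassium hydroxide, [K+].[OH-]
Why: Saponification of the hindered 2,6-disubstituted methyl benzoate needs hot hydroxide in a dipolar solvent, under which aryl benzyl ethers are stable.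

Step 5
Reactants: 9 dimedone (5,5-dimethylcyclohexane-1,3-dione)
Product: 10 2-diazo-5,5-dimethylcyclohexane-1,3-dione
Conditions: 4-acetamidobenzenesulfonyl azide, Et3N, MeCN, 0 °C → rt
Reagents that add atoms: 4-acetamidobenzenesulfonyl azide, CC(=O)Nc1ccc(cc1)S(=O)(=O)N=[N+]=[N-]
Why: Regitz diazo transfer to the doubly activated methylene of a 1,3-dione is a standard, high-yielding reaction type.

Step 6
Reactants: 10 2-diazo-5,5-dimethylcyclohexane-1,3-dione; 8 2,4-bis(benzyloxy)-6-propylbenzoic acid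
Product: 11 2-hydroxy-4,4-dimethyl-6-oxocyclohex-1-en-1-yl 2,4-bis(benzyloxy)-6-propylbenzoate (enol of the 2-aroyloxy-1,3-dione)
Conditions: Rh2(OAc)4 (1 mol %), PhF, 80 °C, slow addition of 10
Reagents that add atoms: none
Why: Rhodium-carbenoid O–H insertion of a carboxylic acid into a 2-diazo-1,3-dicarbonyl compound is fast compared with attack on ether oxygen or arene, and it forms the future ring B C3–O bond without acylating a hindered phenol.

Step 7
Reactants: 11 2-hydroxy-4,4-dimethyl-6-oxocyclohex-1-en-1-yl 2,4-bis(benzyloxy)-6-propylbenzoate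
Product: 12 2-methoxy-4,4-dimethyl-6-oxocyclohex-1-en-1-yl 2,4-bis(benzyloxy)-6-propylbenzoate
Conditions: TMSCHN2, PhMe/MeOH, 0 °C → rt
Reagents that add atoms: trimethylsilyldiazomethane, C[Si](C)(C)C=[N+]=[N-]
Why: The acidic enol of a cyclic 1,3-dione is O-methylated by the diazoalkane under neutral conditions, and because 11 is symmetric only one enol ether can form.

Step 8
Reactants: 12 2-methoxy-4,4-dimethyl-6-oxocyclohex-1-en-1-yl 2,4-bis(benzyloxy)-6-propylbenzoate
Product: 14 6-[(tert-butyldimethylsilyl)oxy]-2-methoxy-4,4-dimethylcyclohexa-1,5-dien-1-yl 2,4-bis(benzyloxy)-6-propylbenzoate, via lithium dienolate 13 (not isolated)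
Conditions: LDA (1.05 equiv), THF, −78 °C; TBSCl, DMPU, −78 → 0 °C
Reagents that add atoms: tert-butyldimethylsilyl chloride, CC(C)(C)[Si](C)(C)Cl
Why: Kinetic deprotonation of a β-alkoxy enone at the α′ carbon (Stork–Danheiser-type enolisation) gives the cross-conjugated dienolate, which is trapped on oxygen; the hindered aroyl ester and the benzyl ethers should tolerate one equivalent of amide base at −78 °C.

Step 9
Reactants: 15 hex-2-ynoic acid
Product: 16 benzyl hex-2-ynoate
Conditions: BnBr, K2CO3, DMF, rt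
Reagents that add atoms: benzyl bromide, BrCc1ccccc1
Why: O-alkylation of the carboxylate by SN2 displacement on benzyl bromide gives the ester under conditions too mild to isomerise the alkyne.

Step 10
Reactants: 14 6-[(tert-butyldimethylsilyl)oxy]-2-methoxy-4,4-dimethylcyclohexa-1,5-dien-1-yl 2,4-bis(benzyloxy)-6-propylbenzoate; 16 benzyl hex-2-ynoate
Product: 18 benzyl 3-{[2,4-bis(benzyloxy)-6-propylbenzoyl]oxy}-4-[(tert-butyldimethylsilyl)oxy]-2-methoxy-6-propylbenzoate, via bicyclo[2.2.2]octadiene adduct 17 (not isolated)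
Conditions: 16 (3 equiv), o-xylene, 150–160 °C, sealed tube
Reagents that add atoms: none
Why: The electron-rich diene 14 and the electron-poor ynoate 16 should combine in a concerted, asynchronous normal-demand [4+2] cycloaddition to the bicyclo[2.2.2]octa-2,5-diene 17, which at the same temperature loses its CH2–CMe2 bridge as 2-methylpropene in a retro-[4+2] step made irreversible by aromatisation. The closest known reaction type is the Alder–Rickert synthesis of resorcylates from 1-alkoxy-3-silyloxycyclohexa-1,3-dienes and 2-alkynoates, and acyclic 1-methoxy-2-acyloxy-3-silyloxybutadienes are established dienes, so the 2-aroyloxy group is a spectator in a known process. Ring B is closed by intermolecular [4+2] annulation in which C1–C2 and C5–C6 form in the same step, and the cycloreversion then converts the bicycle into the single six-membered arene. The only stereocentres are the two bridgeheads of 17, fixed by the bicyclic geometry and erased on aromatisation, so nothing has to be controlled. The step needs regioselectivity: the methoxy group (vinylogously) and the silyloxy group both place the largest HOMO coefficient on the unsubstituted diene terminus (future C5), which should bond to the propyl-bearing β-carbon of the ynoate, so that propyl ends on C6 and the ester on C1. Only extrusion of the saturated two-carbon bridge leads to an arene, which secures the direction of the fragmentation.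

Step 11
Reactants: 18 benzyl 3-{[2,4-bis(benzyloxy)-6-propylbenzoyl]oxy}-4-[(tert-butyldimethylsilyl)oxy]-2-methoxy-6-propylbenzoate
Product: 19 benzyl 3-{[2,4-bis(benzyloxy)-6-propylbenzoyl]oxy}-4-hydroxy-2-methoxy-6-propylbenzoate
Conditions: TBAF, AcOH, THF, 0 °C
Reagents that add atoms: none
Why: Fluoride cleaves the aryl silyl ether, and the acetic acid buffer keeps the liberated C4 phenol protonated so that the neighbouring C3 aroyl group should not migrate and no ester is cleaved.

Step 12
Reactants: 19 benzyl 3-{[2,4-bis(benzyloxy)-6-propylbenzoyl]oxy}-4-hydroxy-2-methoxy-6-propylbenzoate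
Product: 20 3-[(2,4-dihydroxy-6-propylbenzoyl)oxy]-4-hydroxy-2-methoxy-6-propylbenzoic acid (target)
Conditions: H2 (1 atm), 10% Pd/C, EtOAc, rt
Reagents that add atoms: none
Why: Catalytic hydrogenolysis removes the two benzyl ethers and the benzyl ester in one operation and leaves the aryl ester link and both arenes untouched.

**Compound list**
1 | dimethyl malonate | COC(=O)CC(=O)OC | starting material
2 | (E)-hept-3-en-2-one | CCC/C=C/C(C)=O | starting material
3 | dimethyl 2-(2-oxoheptan-4-yl)propanedioate (racemic Michael adduct) | CCCC(CC(C)=O)C(C(=O)OC)C(=O)OC | intermediate (not isolated)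
4 | methyl 2-hydroxy-4-oxo-6-propylcyclohex-2-ene-1-carboxylate (racemic, diastereomer mixture) | CCCC1CC(=O)C=C(O)C1C(=O)OC | intermediate
5 | methyl 3-bromo-2-hydroxy-4-oxo-6-propylcyclohex-2-ene-1-carboxylate (racemic) | CCCC1CC(=O)C(Br)=C(O)C1C(=O)OC | intermediate (not isolated)
6 | methyl 2,4-dihydroxy-6-propylbenzoate | CCCc1cc(O)cc(O)c1C(=O)OC | intermediate
7 | methyl 2,4-bis(benzyloxy)-6-propylbenzoate | CCCc1cc(OCc2ccccc2)cc(OCc2ccccc2)c1C(=O)OC | intermediate
8 | 2,4-bis(benzyloxy)-6-propylbenzoic acid | CCCc1cc(OCc2ccccc2)cc(OCc2ccccc2)c1C(=O)O | intermediate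
9 | dimedone (5,5-dimethylcyclohexane-1,3-dione) | CC1(C)CC(=O)CC(=O)C1 | starting material
10 | 2-diazo-5,5-dimethylcyclohexane-1,3-dione | CC1(C)CC(=O)C(=[N+]=[N-])C(=O)C1 | intermediate
11 | 2-hydroxy-4,4-dimethyl-6-oxocyclohex-1-en-1-yl 2,4-bis(benzyloxy)-6-propylbenzoate | CCCc1cc(OCc2ccccc2)cc(OCc2ccccc2)c1C(=O)OC1=C(O)CC(C)(C)CC1=O | intermediate
12 | 2-methoxy-4,4-dimethyl-6-oxocyclohex-1-en-1-yl 2,4-bis(benzyloxy)-6-propylbenzoate | CCCc1cc(OCc2ccccc2)cc(OCc2ccccc2)c1C(=O)OC1=C(OC)CC(C)(C)CC1=O | intermediate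
13 | lithium 6-{[2,4-bis(benzyloxy)-6-propylbenzoyl]oxy}-5-methoxy-3,3-dimethylcyclohexa-1,5-dien-1-olate | COC1=C(OC(=O)c2c(CCC)cc(OCc3ccccc3)cc2OCc2ccccc2)C([O-])=CC(C)(C)C1.[Li+] | intermediate (not isolated)
14 | 6-[(tert-butyldimethylsilyl)oxy]-2-methoxy-4,4-dimethylcyclohexa-1,5-dien-1-yl 2,4-bis(benzyloxy)-6-propylbenzoate | COC1=C(OC(=O)c2c(CCC)cc(OCc3ccccc3)cc2OCc2ccccc2)C(O[Si](C)(C)C(C)(C)C)=CC(C)(C)C1 | intermediate
15 | hex-2-ynoic acid | CCCC#CC(=O)O | starting material
16 | benzyl hex-2-ynoate | CCCC#CC(=O)OCc1ccccc1 | intermediate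
17 | benzyl 6-{[2,4-bis(benzyloxy)-6-propylbenzoyl]oxy}-5-[(tert-butyldimethylsilyl)oxy]-1-methoxy-8,8-dimethyl-3-propylbicyclo[2.2.2]octa-2,5-diene-2-carboxylate (racemic) | COC12CC(C)(C)C(C(CCC)=C1C(=O)OCc1ccccc1)C(O[Si](C)(C)C(C)(C)C)=C2OC(=O)c1c(CCC)cc(OCc3ccccc3)cc1OCc1ccccc1 | intermediate (not isolated)
18 | benzyl 3-{[2,4-bis(benzyloxy)-6-propylbenzoyl]oxy}-4-[(tert-butyldimethylsilyl)oxy]-2-methoxy-6-propylbenzoate | CCCc1cc(O[Si](C)(C)C(C)(C)C)c(OC(=O)c2c(CCC)cc(OCc3ccccc3)cc2OCc2ccccc2)c(OC)c1C(=O)OCc1ccccc1 | intermediate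
19 | benzyl 3-{[2,4-bis(benzyloxy)-6-propylbenzoyl]oxy}-4-hydroxy-2-methoxy-6-propylbenzoate | CCCc1cc(O)c(OC(=O)c2c(CCC)cc(OCc3ccccc3)cc2OCc2ccccc2)c(OC)c1C(=O)OCc1ccccc1 | intermediate
20 | 3-[(2,4-dihydroxy-6-propylbenzoyl)oxy]-4-hydroxy-2-methoxy-6-propylbenzoic acid | CCCc1cc(O)cc(O)c1C(=O)Oc1c(O)cc(CCC)c(C(=O)O)c1OC | target

**Step count**
Total step count: 12.
Longest linear sequence: 10 steps (steps 1, 2, 3, 4, 6, 7, 8, 10, 11, 12).

**Steps most likely to fail**

Step 10. Cycloaddition of an internal, β-alkyl ynoate may be slower than thermal degradation of the diene (loss or migration of the silyl group, aroyl migration), and part of the ynoate may add with reversed orientation. The fallback brings in the carboxyl carbon at the aldehyde oxidation level with a much stronger dienophile.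
- It sets out from 14, which is heated with commercial hex-2-ynal in toluene at 90–110 °C.
- This should give, through the bicyclic adduct 6-{[2,4-bis(benzyloxy)-6-propylbenzoyl]oxy}-5-[(tert-butyldimethylsilyl)oxy]-1-methoxy-8,8-dimethyl-3-propylbicyclo[2.2.2]octa-2,5-diene-2-carbaldehyde F1 and loss of 2-methylpropene, the aldehyde 6-[(tert-butyldimethylsilyl)oxy]-3-formyl-2-methoxy-4-propylphenyl 2,4-bis(benzyloxy)-6-propylbenzoate F2.
- Pinnick oxidation (NaClO2, NaH2PO4, 2-methylbut-2-ene, t-BuOH/H2O) would give 3-{[2,4-bis(benzyloxy)-6-propylbenzoyl]oxy}-4-[(tert-butyldimethylsilyl)oxy]-2-methoxy-6-propylbenzoic acid F3.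
- Carboxylate benzylation (BnBr, KHCO3, DMF) brings the route back at 18.

Step 8. Deprotonation may occur in part at the γ-carbon, which would transpose the methoxy and silyloxy groups in ring B. The lithium dienolate may also pass its aroyl group to the neighbouring enolate oxygen, and the diene may hydrolyse on isolation. The fallback removes the regiochemical question by silylating both oxygens and differentiating them after aromatisation, by chelation.
- It sets out from 11, which with TBSOTf and Et3N in CH2Cl2 at 0 °C should give the single possible diene 2,6-bis[(tert-butyldimethylsilyl)oxy]-4,4-dimethylcyclohexa-1,5-dien-1-yl 2,4-bis(benzyloxy)-6-propylbenzoate F4.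
- Heating F4 with 16 as in step 10 would lead, through the adduct benzyl 6-{[2,4-bis(benzyloxy)-6-propylbenzoyl]oxy}-1,5-bis[(tert-butyldimethylsilyl)oxy]-8,8-dimethyl-3-propylbicyclo[2.2.2]octa-2,5-diene-2-carboxylate F5, to benzyl 3-{[2,4-bis(benzyloxy)-6-propylbenzoyl]oxy}-2,4-bis[(tert-butyldimethylsilyl)oxy]-6-propylbenzoate F6.
- TBAF/AcOH would give benzyl 3-{[2,4-bis(benzyloxy)-6-propylbenzoyl]oxy}-2,4-dihydroxy-6-propylbenzoate F7.
- TBSCl and imidazole in DMF should silylate only the C4 hydroxyl, because the C2 hydroxyl is hydrogen-bonded to the ester carbonyl, giving benzyl 3-{[2,4-bis(benzyloxy)-6-propylbenzoyl]oxy}-4-[(tert-butyldimethylsilyl)oxy]-2-hydroxy-6-propylbenzoate F8.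
- Methylation of the chelated hydroxyl with MeI and Ag2O brings the route back at 18.

Step 6. The carbenoid may be diverted into ring contraction by Wolff-type rearrangement, into attack on a benzyl ether oxygen or an arene of 8, or into a second insertion into the enol O–H of the product. The fallback avoids a metal carbenoid and uses hypervalent iodine chemistry.
- It sets out from 9, which with PhI(OAc)2 and KOH in MeOH at 0 °C gives the phenyliodonium ylide 5,5-dimethyl-3-oxo-2-(phenyliodonio)cyclohex-1-en-1-olate F9.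
- Treating F9 with acid 8 in CH2Cl2 at rt to 40 °C should protonate the ylide to the iodonium carboxylate, which collapses with loss of iodobenzene and brings the route back at 11.

**Further compounds**
F1 | step 10 | 6-{[2,4-bis(benzyloxy)-6-propylbenzoyl]oxy}-5-[(tert-butyldimethylsilyl)oxy]-1-methoxy-8,8-dimethyl-3-propylbicyclo[2.2.2]octa-2,5-diene-2-carbaldehyde (racemic) | COC12CC(C)(C)C(C(CCC)=C1C=O)C(O[Si](C)(C)C(C)(C)C)=C2OC(=O)c1c(CCC)cc(OCc3ccccc3)cc1OCc1ccccc1
F2 | step 10 | 6-[(tert-butyldimethylsilyl)oxy]-3-formyl-2-methoxy-4-propylphenyl 2,4-bis(benzyloxy)-6-propylbenzoate | CCCc1cc(O[Si](C)(C)C(C)(C)C)c(OC(=O)c2c(CCC)cc(OCc3ccccc3)cc2OCc2ccccc2)c(OC)c1C=O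
F3 | step 10 | 3-{[2,4-bis(benzyloxy)-6-propylbenzoyl]oxy}-4-[(tert-butyldimethylsilyl)oxy]-2-methoxy-6-propylbenzoic acid | CCCc1cc(O[Si](C)(C)C(C)(C)C)c(OC(=O)c2c(CCC)cc(OCc3ccccc3)cc2OCc2ccccc2)c(OC)c1C(=O)O
F4 | step 8 | 2,6-bis[(tert-butyldimethylsilyl)oxy]-4,4-dimethylcyclohexa-1,5-dien-1-yl 2,4-bis(benzyloxy)-6-propylbenzoate | CC1(C)CC(O[Si](C)(C)C(C)(C)C)=C(OC(=O)c2c(CCC)cc(OCc3ccccc3)cc2OCc2ccccc2)C(O[Si](C)(C)C(C)(C)C)=C1
F5 | step 8 | benzyl 6-{[2,4-bis(benzyloxy)-6-propylbenzoyl]oxy}-1,5-bis[(tert-butyldimethylsilyl)oxy]-8,8-dimethyl-3-propylbicyclo[2.2.2]octa-2,5-diene-2-carboxylate (racemic) | CC(C)(C)[Si](C)(C)OC12CC(C)(C)C(C(CCC)=C1C(=O)OCc1ccccc1)C(O[Si](C)(C)C(C)(C)C)=C2OC(=O)c1c(CCC)cc(OCc3ccccc3)cc1OCc1ccccc1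
F6 | step 8 | benzyl 3-{[2,4-bis(benzyloxy)-6-propylbenzoyl]oxy}-2,4-bis[(tert-butyldimethylsilyl)oxy]-6-propylbenzoate | CCCc1cc(O[Si](C)(C)C(C)(C)C)c(OC(=O)c2c(CCC)cc(OCc3ccccc3)cc2OCc2ccccc2)c(O[Si](C)(C)C(C)(C)C)c1C(=O)OCc1ccccc1
F7 | step 8 | benzyl 3-{[2,4-bis(benzyloxy)-6-propylbenzoyl]oxy}-2,4-dihydroxy-6-propylbenzoate | CCCc1cc(O)c(OC(=O)c2c(CCC)cc(OCc3ccccc3)cc2OCc2ccccc2)c(O)c1C(=O)OCc1ccccc1
F8 | step 8 | benzyl 3-{[2,4-bis(benzyloxy)-6-propylbenzoyl]oxy}-4-[(tert-butyldimethylsilyl)oxy]-2-hydroxy-6-propylbenzoate | CCCc1cc(O[Si](C)(C)C(C)(C)C)c(OC(=O)c2c(CCC)cc(OCc3ccccc3)cc2OCc2ccccc2)c(O)c1C(=O)OCc1ccccc1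
F9 | step 6 | 5,5-dimethyl-3-oxo-2-(phenyliodonio)cyclohex-1-en-1-olate | CC1(C)CC(=O)C([I+]c2ccccc2)=C([O-])C1
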